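**Strategy.** The cyclopentane ring of the cis-fused hydroazulene is cut at C1–C5, the ring-fusion bond between the two fully substituted carbons, and at C3–C4 (carotane numbering: C1 bears the methyl, C4 the isopropyl, C5 the hydroxyl, C10 the ester). The precursor is the acyclic (Z)-trienedione 11. In one flask a chiral copper hydride converts its α-methylene ketone into the C1 methyl enolate, which closes the seven-membered ring onto the C5 ketone; a tin hydride then closes the five-membered ring from C3 onto the isobutenyl group, creating the isopropyl. The step exploits the C10 ketone/C5 hydroxyl aldol relation across C1 and the isopropyl-bearing C4.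

Key step: step 9

Remark on numbering: atom labels in the text follow carotane numbering (C1 ring-fusion carbon with methyl, C2, C3, C4 isopropyl carbon, C5 carbinol, C6, C7, C8 vinylic-methyl carbon, C9, C10 oxygen-bearing carbon); systematic names use their own locants.

Remark on the chemistry: the sense of induction of the chiral copper hydride cannot be assigned with certainty in advance; the ligand enantiomer that leads to the (3aS,8aS) ketol is used.

Step 1
Reactants: 1 prop-2-yn-1-ol
Product: 2 (2Z)-3-iodo-2-methylprop-2-en-1-ol
Conditions: MeMgBr (2.5 equiv), CuI (10 mol %), THF, −10 → 23 °C; then I2, −10 °C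
Reagents that add atoms: methylmagnesium bromide C[Mg]Br; iodine II
Why: Copper-catalysed anti-carbomagnesiation of the propargylic magnesium alkoxide should put methyl on the internal carbon and magnesium on the terminal carbon cis to the CH2O group (cyclic alkoxide chelate), and iodinolysis with retention then gives the (Z)-iodide (alkoxide-directed carbometalation of a propargylic alcohol).

Step 2
Reactants: 2 (2Z)-3-iodo-2-methylprop-2-en-1-ol
Product: 3 (1Z)-3-bromo-1-iodo-2-methylprop-1-ene
Conditions: CBr4, PPh3, CH2Cl2, 0 °C
Reagents that add atoms: carbon tetrabromide BrC(Br)(Br)Br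
Why: Appel reaction; bromide displaces the oxyphosphonium group at the primary allylic carbon and the alkene geometry is not touched.

Step 3
Reactants: 4 4-methylpent-3-en-2-one (mesityl oxide); 3 (1Z)-3-bromo-1-iodo-2-methylprop-1-ene
Product: 5 (7Z)-8-iodo-2,7-dimethylocta-2,7-dien-4-one
Conditions: LiN(iPr)2, THF, −78 °C; then 3, DMPU, −78 → −30 °C
Reagents that add atoms: none
Why: Kinetic deprotonation of the enone at its methyl group gives the cross-conjugated lithium enolate, which should be alkylated by the reactive allylic bromide while the vinyl iodide stays inert (enolate alkylation).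

Step 4
Reactants: 6 4-chlorobutan-1-ol
Product: 7 4-(phenylselanyl)butan-1-ol
Conditions: (PhSe)2, NaBH4, EtOH, 0 °C; then 6, 60 °C
Reagents that add atoms: diphenyl diselenide c1ccc(cc1)[Se][Se]c1ccccc1
Why: NaBH4 cleaves the diselenide to the soft, weakly basic selenolate, which should displace the primary chloride without closing the chloro alcohol to tetrahydrofuran (SN2 substitution).

Step 5
Reactants: 7 4-(phenylselanyl)butan-1-ol
Product: 8 4-(phenylselanyl)butanal
Conditions: (COCl)2, DMSO, CH2Cl2, −78 °C; then Et3N, −78 → 0 °C
Reagents that add atoms: none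
Why: Swern oxidation; the activated sulfoxide oxidises the primary alcohol at low temperature and should leave the aryl alkyl selenide intact.

Step 6
Reactants: 8 4-(phenylselanyl)butanal
Product: 9 2-methylidene-4-(phenylselanyl)butanal
Conditions: aq. CH2O (37 %), pyrrolidine (10 mol %), EtCO2H (10 mol %), iPrOH, 45 °C
Reagents that add atoms: formaldehyde C=O
Why: Amine/acid-catalysed α-methylenation of an α-unbranched aldehyde (enamine Mannich addition to the iminium of formaldehyde, then elimination of the amine).

Step 7
Reactants: 5 (7Z)-8-iodo-2,7-dimethylocta-2,7-dien-4-one; 9 2-methylidene-4-(phenylselanyl)butanal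
Product: 10 (5Z)-4-hydroxy-6,11-dimethyl-3-methylidene-1-(phenylselanyl)dodeca-5,10-dien-9-one (both C4 epimers)
Conditions: CrCl2 (4 equiv), NiCl2 (2 mol %), DMSO, 23 °C
Reagents that add atoms: none
Why: Nozaki–Hiyama–Kishi coupling; the alkenylchromium species formed with retention of the (Z) geometry adds 1,2 to the aldehyde only, so the ketone, the enone and the selenide are tolerated, and the carbinol configuration is irrelevant because it is oxidised next.

Step 8
Reactants: 10 (5Z)-4-hydroxy-6,11-dimethyl-3-methylidene-1-(phenylselanyl)dodeca-5,10-dien-9-one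
Product: 11 (5Z)-6,11-dimethyl-3-methylidene-1-(phenylselanyl)dodeca-5,10-diene-4,9-dione
Conditions: MnO2 (activated, excess), CH2Cl2, 23 °C
Reagents that add atoms: none
Why: Heterogeneous MnO2 oxidation is selective for the doubly allylic alcohol and should not oxidise the selenide or isomerise the (Z) enone.

Step 9
Reactants: 11 (5Z)-6,11-dimethyl-3-methylidene-1-(phenylselanyl)dodeca-5,10-diene-4,9-dione
Product: 14 (3R,3aS,8aS)-3a-hydroxy-6,8a-dimethyl-3-(propan-2-yl)-2,3,3a,4,5,8a-hexahydroazulen-8(1H)-one, via cycloheptenone silyl ether 12 (not isolated), via bicyclic silyl ether 13 (not isolated)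
Conditions: Cu(OAc)2·H2O (5 mol %), enantiopure DTBM-SEGPHOS (5.5 mol %), (EtO)2MeSiH (1.1 equiv), PhMe (0.02 M), −25 → 0 °C; then Bu3SnH (1.4 equiv, slow addition), AIBN (0.2 equiv), 80 °C; then 1 M HCl, THF, 0 °C
Reagents that add atoms: none
Why: The ligated CuH adds hydride to the unhindered methylene terminus of the cross-conjugated dienone (making the C1 methyl), and the chiral copper enolate, with the small methyl cis to the bulky ligated oxygen, adds through a closed chelated transition state to the C5 ketone (C1–C5) before silyl transfer gives 12; Bu3Sn• then abstracts the phenylselanyl group and the primary C3 radical closes onto C4 of the isobutenyl group, the resulting tertiary radical taking hydrogen from Bu3SnH to become the isopropyl group (C3–C4), and acid work-up frees the tertiary alcohol. The closest known reaction types are the copper hydride catalysed intramolecular reductive aldol cyclisation of enones onto ketones and the 5-hexenyl radical cyclisation of alkyl phenyl selenides, run here in one flask. The seven-membered ring closes in the 7-(enolendo)-exo-trig mode (aldol) and the five-membered ring in the 5-exo-trig mode (radical). C1 and C5 are set together: the chelate between the enolate oxygen and the C5 carbonyl oxygen places the C5 oxygen on the side of the C1 methyl (cis hydroxyl and methyl, hence the cis ring fusion after the second closure), and the bisphosphine on copper selects the enolate face and so the absolute configuration; C4 is set by A(1,3) strain, which holds the C5 oxygen in the plane of the isobutenyl double bond so that the new isopropyl group ends cis to the hydroxyl. The step needs 1,4-reduction of only the unsubstituted enone terminus, which the β,β-disubstitution of the two other enones and the single equivalent of Si–H should secure, and it needs 5-exo attack on the isobutenyl group rather than addition to the ring enone, which the faster closure onto an electron-neutral alkene giving a tertiary radical should secure.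

Step 10
Reactants: 14 (3R,3aS,8aS)-3a-hydroxy-6,8a-dimethyl-3-(propan-2-yl)-2,3,3a,4,5,8a-hexahydroazulen-8(1H)-one
Product: 15 (3R,3aS,8R,8aR)-6,8a-dimethyl-3-(propan-2-yl)-1,2,3,3a,4,5,8,8a-octahydroazulene-3a,8-diol
Conditions: Me4NBH(OAc)3, MeCN/AcOH (1:1), −25 °C
Reagents that add atoms: none
Why: Saksena–Evans reduction; the C5 hydroxyl exchanges onto boron and delivers hydride intramolecularly 1,2 to the face of the C10 carbonyl on its own side, so the new C10 hydroxyl should end anti to the C5 hydroxyl (trans to the C1 methyl).

Step 11
Reactants: 15 (3R,3aS,8R,8aR)-6,8a-dimethyl-3-(propan-2-yl)-1,2,3,3a,4,5,8,8a-octahydroazulene-3a,8-diol; 16 4-methoxybenzoyl chloride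
Product: 17 (3R,3aS,8R,8aR)-3a-hydroxy-6,8a-dimethyl-3-(propan-2-yl)-1,2,3,3a,4,5,8,8a-octahydroazulen-8-yl 4-methoxybenzoate (CNP0158828.3)
Conditions: 16, Et3N, DMAP (cat.), CH2Cl2, 0 → 23 °C
Reagents that add atoms: none
Why: DMAP-catalysed acylation should take place at the secondary allylic hydroxyl only, the tertiary ring-fusion hydroxyl being too hindered to react, and no stereocenter is touched.

**Compound list**

1 | prop-2-yn-1-ol | C#CCO | starting material
2 | (2Z)-3-iodo-2-methylprop-2-en-1-ol | OC/C(C)=C\I | intermediate
3 | (1Z)-3-bromo-1-iodo-2-methylprop-1-ene | BrC/C(C)=C\I | intermediate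
4 | 4-methylpent-3-en-2-one (mesityl oxide) | CC(=O)C=C(C)C | starting material
5 | (7Z)-8-iodo-2,7-dimethylocta-2,7-dien-4-one | CC(C)=CC(=O)CC/C(C)=C\I | intermediate
6 | 4-chlorobutan-1-ol | OCCCCCl | starting material
7 | 4-(phenylselanyl)butan-1-ol | OCCCC[Se]c1ccccc1 | intermediate
8 | 4-(phenylselanyl)butanal | O=CCCC[Se]c1ccccc1 | intermediate
9 | 2-methylidene-4-(phenylselanyl)butanal | C=C(CC[Se]c1ccccc1)C=O | intermediate
10 | (5Z)-4-hydroxy-6,11-dimethyl-3-methylidene-1-(phenylselanyl)dodeca-5,10-dien-9-one, both C4 epimers | C=C(CC[Se]c1ccccc1)C(O)/C=C(C)\CCC(=O)C=C(C)C | intermediate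
11 | (5Z)-6,11-dimethyl-3-methylidene-1-(phenylselanyl)dodeca-5,10-diene-4,9-dione | C=C(CC[Se]c1ccccc1)C(=O)/C=C(C)\CCC(=O)C=C(C)C | intermediate
12 | (6S,7S)-6-{[diethoxy(methyl)silyl]oxy}-3,7-dimethyl-6-(2-methylprop-1-en-1-yl)-7-[2-(phenylselanyl)ethyl]cyclohept-2-en-1-one (silyloxy cis to the C7 methyl) | O=C1C=C(C)CC[C@](O[Si](C)(OCC)OCC)(C=C(C)C)[C@]1(C)CC[Se]c2ccccc2 | intermediate
13 | (3R,3aS,8aS)-3a-{[diethoxy(methyl)silyl]oxy}-6,8a-dimethyl-3-(propan-2-yl)-2,3,3a,4,5,8a-hexahydroazulen-8(1H)-one | O=C1C=C(C)CC[C@]2(O[Si](C)(OCC)OCC)[C@@H](C(C)C)CC[C@]12C | intermediate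
14 | (3R,3aS,8aS)-3a-hydroxy-6,8a-dimethyl-3-(propan-2-yl)-2,3,3a,4,5,8a-hexahydroazulen-8(1H)-one (hydroxyl, angular methyl and isopropyl all cis) | O=C1C=C(C)CC[C@]2(O)[C@@H](C(C)C)CC[C@]12C | intermediate
15 | (3R,3aS,8R,8aR)-6,8a-dimethyl-3-(propan-2-yl)-1,2,3,3a,4,5,8,8a-octahydroazulene-3a,8-diol | O[C@@H]1C=C(C)CC[C@]2(O)[C@@H](C(C)C)CC[C@]12C | intermediate
16 | 4-methoxybenzoyl chloride | COc1ccc(cc1)C(Cl)=O | starting material
17 | (3R,3aS,8R,8aR)-3a-hydroxy-6,8a-dimethyl-3-(propan-2-yl)-1,2,3,3a,4,5,8,8a-octahydroazulen-8-yl 4-methoxybenzoate | COc1ccc(C(=O)O[C@@H]2C=C(C)CC[C@]3(O)[C@@H](C(C)C)CC[C@]23C)cc1 | target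

**Step count and risks**

Total step count: 11. Longest linear sequence: 8 steps (steps 1, 2, 3, 7, 8, 9, 10, 11); steps 4 to 6 form the second branch.

Steps most likely to fail:

Step 9. Three processes can spoil it. The copper enolate may be silylated before it closes the seven-membered ring, or may add with low facial selectivity. In the tin hydride stage the primary C3 radical may add to the conjugated double bond of the ring enone instead of closing 5-exo onto the isobutenyl group. Copper and silane residues may also break the radical chain. The fallback changes the order of events so that no radical-accepting enone is present when the five-membered ring is closed. It sets out from 11: the copper hydride stage alone is run and 12 is hydrolysed on work-up (dilute HCl, THF) to the isolated ketol (6S,7S)-6-hydroxy-3,7-dimethyl-6-(2-methylprop-1-en-1-yl)-7-[2-(phenylselanyl)ethyl]cyclohept-2-en-1-one F1. Its ring ketone is then reduced under hydroxyl direction (Me4NBH(OAc)3, MeCN/AcOH) to the anti diol (1R,6S,7R)-3,7-dimethyl-6-(2-methylprop-1-en-1-yl)-7-[2-(phenylselanyl)ethyl]cyclohept-2-ene-1,6-diol F2. Radical cyclisation of this diol (Bu3SnH, AIBN, PhH, 80 °C) should give 15, where the route is rejoined before step 11.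

Step 10. The tertiary hydroxyl may exchange onto boron too slowly, so that undirected hydride delivery or conjugate reduction takes over and the C10 configuration is lost. The fallback sets out from 14 and uses an undirected 1,2-reduction (NaBH4, CeCl3·7H2O, MeOH, Luche reduction). If this gives mainly the syn diol (3R,3aS,8S,8aR)-6,8a-dimethyl-3-(propan-2-yl)-1,2,3,3a,4,5,8,8a-octahydroazulene-3a,8-diol F3, a Mitsunobu esterification with 4-methoxybenzoic acid (PPh3, DIAD, THF) inverts C10 and installs the ester in the same operation. The route is rejoined at the target 17.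

Step 3. Proton transfer between the kinetic enolate and the product may lead to the extended dienolate, to alkylation at the wrong carbon and to double alkylation. The fallback sets out from 3: the lithium enolate of N-methoxy-N-methylacetamide (LiN(iPr)2, THF, −78 °C) is alkylated with 3 to give (4Z)-5-iodo-N-methoxy-N,4-dimethylpent-4-enamide F4. Addition of (2-methylprop-1-en-1-yl)magnesium bromide (THF, 0 °C) should stop at the ketone and give 5, where the route is rejoined.

**Further compounds**

F1 | step 9 | (6S,7S)-6-hydroxy-3,7-dimethyl-6-(2-methylprop-1-en-1-yl)-7-[2-(phenylselanyl)ethyl]cyclohept-2-en-1-one | O=C1C=C(C)CC[C@](O)(C=C(C)C)[C@]1(C)CC[Se]c2ccccc2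
F2 | step 9 | (1R,6S,7R)-3,7-dimethyl-6-(2-methylprop-1-en-1-yl)-7-[2-(phenylselanyl)ethyl]cyclohept-2-ene-1,6-diol | O[C@@H]1C=C(C)CC[C@](O)(C=C(C)C)[C@]1(C)CC[Se]c2ccccc2
F3 | step 10 | (3R,3aS,8S,8aR)-6,8a-dimethyl-3-(propan-2-yl)-1,2,3,3a,4,5,8,8a-octahydroazulene-3a,8-diol | O[C@H]1C=C(C)CC[C@]2(O)[C@@H](C(C)C)CC[C@]12C
F4 | step 3 | (4Z)-5-iodo-N-methoxy-N,4-dimethylpent-4-enamide | CON(C)C(=O)CC/C(C)=C\I
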